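**Plan**
- Numbering used throughout: carbocycle C1–C14 (C1 carries the exocyclic CH2, C4/C5 the oxirane, C8 and C10 are the lactone bridgeheads, C11 and C14 the carbinols); lactone carbons C15 (CHMe) and C16 (C=O).
- Cuts, in retrosynthetic order: oxirane oxygen and silyl group; C3–C4 (opens the 14-membered ring to an iodoalkane/iodoalkene); C15–CH3; C10–O (from a 10,11-epoxide and the C16 acid); C15 (one-carbon homologation); C8–C9 (enolate allylation); C14–C1 (alkenyl addition to an aldehyde).
- Forward: geranyl acetate gives C9–C14, 3-bromobut-3-en-1-ol gives C1–C3, hex-5-yn-1-ol gives C4–C8 and C16. The chain is joined at C14–C1, then C8–C9. The δ-lactone ring closes first, the 14-membered ring second (C3–C4), the oxirane last.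
- Enabling feature: C3 is an unactivated primary CH2 and C4 is the CH end of the C4–C5 oxirane, i.e. of an (E)-trisubstituted alkene. Both can be carried as C–I electrophiles and joined reductively at nickel, so no organometallic has to coexist with the lactone, the hydroxyl or the second alkene.
- Stereochemistry: C8 from an (S)-benzyloxazolidinone alkylation; C14 from an oxazaborolidine reduction; C10/C11 and C4/C5 from two epoxidations with the same L-fructose-derived ketone (C10 is inverted on lactonisation); C15 from trans-methylation of the lactone enolate.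

Key step: step 19

Remark: the L-fructose-derived Shi ketone is assumed to give (S,S)-epoxides from (E)-alkenes of the type RCH=C(Me)R′, the mirror image of the known outcome with the D-fructose-derived ketone.

**Step 1**
Reactants: 1 hex-5-yn-1-ol
Product: 3 (E)-6-iodo-5-methylhex-5-en-1-ol, via alkenylalane 2 (not isolated)
Conditions: Me3Al (3 equiv), Cp2ZrCl2 (25 mol%), CH2Cl2, 0 °C → rt; then I2, THF, −30 → 0 °C
Reagents that add atoms: trimethylaluminium C[Al](C)C; iodine II
Why: Negishi zirconium-catalysed syn-carboalumination should place the methyl on the internal and aluminium on the terminal alkyne carbon, and iodinolysis with retention should fix the (E)-iodoalkene that becomes C4=C5 with its methyl.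

**Step 2**
Reactants: 3 (E)-6-iodo-5-methylhex-5-en-1-ol
Product: 5 (E)-6-iodo-5-methylhex-5-enoic acid, via aldehyde 4 (not isolated)
Conditions: TEMPO (20 mol%), PhI(OAc)2 (2.2 equiv), MeCN/H2O (1:1), rt
Reagents that add atoms: water O
Why: Oxoammonium (TEMPO) oxidation of the primary alcohol should run through the aldehyde hydrate to the acid and leave the iodoalkene untouched.

**Step 3**
Reactants: 5 (E)-6-iodo-5-methylhex-5-enoic acid; 6 (S)-4-benzyl-1,3-oxazolidin-2-one
Product: 8 (S)-4-benzyl-3-[(E)-6-iodo-5-methylhex-5-enoyl]-1,3-oxazolidin-2-one, via mixed pivalic anhydride 7 (not isolated)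
Conditions: pivaloyl chloride, Et3N, THF, −20 °C; then 6, LiCl, −20 °C → rt
Reagents that add atoms: pivaloyl chloride CC(C)(C)C(Cl)=O (held in 7 only)
Why: Mixed-anhydride N-acylation of the oxazolidinone under LiCl/Et3N activation should attach the auxiliary without exposing the iodoalkene to an alkyllithium.

**Step 4**
Reactants: 9 3-bromobut-3-en-1-ol
Product: 10 2-bromo-4-chlorobut-1-ene
Conditions: PPh3, N-chlorosuccinimide, CH2Cl2, 0 °C → rt
Reagents that add atoms: N-chlorosuccinimide O=C1CCC(=O)N1Cl
Why: Appel-type chlorination of the primary alcohol should give a chloride that serves as a robust latent iodide for C3.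

**Step 5**
Reactants: 11 geranyl acetate
Product: 13 (2E)-3-methyl-6-oxohex-2-en-1-yl acetate, via ozonide 12 (not isolated)
Conditions: O3 (1 equiv), CH2Cl2, −78 °C; then Me2S, −78 °C → rt
Reagents that add atoms: ozone [O-][O+]=O
Why: Ozonolysis should take the electron-rich 6,7-alkene ahead of the 2,3-alkene, which the allylic acetate deactivates, and reductive work-up should give the aldehyde that becomes C14.

**Step 6**
Reactants: 13 (2E)-3-methyl-6-oxohex-2-en-1-yl acetate; 10 2-bromo-4-chlorobut-1-ene
Product: 15 rac-(2E)-9-chloro-6-hydroxy-3-methyl-7-methylidenenon-2-en-1-yl acetate, via alkenylchromium dichloride 14 (not isolated)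
Conditions: CrCl2 (4 equiv), NiCl2 (2 mol%), DMF, rt
Reagents that add atoms: chromium dichloride Cl[Cr]Cl (held in 14 only)
Why: The Nozaki–Hiyama–Kishi reaction should add the alkenyl bromide to the aldehyde only, sparing the acetate and the alkyl chloride, and so form C14–C1 with the exocyclic methylene in place (the racemic carbinol is corrected in steps 7 and 8).

**Step 7**
Reactants: 15 rac-allylic alcohol
Product: 16 (2E)-9-chloro-3-methyl-7-methylidene-6-oxonon-2-en-1-yl acetate
Conditions: Dess–Martin periodinane, NaHCO3, CH2Cl2, 0 °C → rt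
Reagents that add atoms: none
Why: Dess–Martin oxidation should give the α-methylene ketone under neutral conditions; it is used at once.

**Step 8**
Reactants: 16 α-methylene ketone
Product: 17 (2E,6S)-9-chloro-6-hydroxy-3-methyl-7-methylidenenon-2-en-1-yl acetate
Conditions: (R)-2-methyl-CBS-oxazaborolidine (20 mol%), catecholborane (1.5 equiv), toluene, −78 °C
Reagents that add atoms: none
Why: In the Corey–Bakshi–Shibata reduction the 2-substituted alkenyl group should act as the large substituent, so the (R)-catalyst should deliver hydride to the face that gives the (S)-carbinol (C14); catecholborane at low temperature avoids hydroboration.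

**Step 9**
Reactants: 17 (S)-allylic alcohol
Product: 18 (2E,6S)-6-[(tert-butyldimethylsilyl)oxy]-9-chloro-3-methyl-7-methylidenenon-2-en-1-yl acetate
Conditions: tert-butyldimethylsilyl chloride, imidazole, DMF, rt
Reagents that add atoms: tert-butyldimethylsilyl chloride CC(C)(C)[Si](C)(C)Cl
Why: Standard silylation should mask the C14 hydroxyl through the base, oxidant and nickel steps that follow.

**Step 10**
Reactants: 18 silyl ether acetate
Product: 19 (2E,6S)-6-[(tert-butyldimethylsilyl)oxy]-9-chloro-3-methyl-7-methylidenenon-2-en-1-ol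
Conditions: K2CO3 (20 mol%), MeOH, 0 °C → rt
Reagents that add atoms: none
Why: Base-catalysed transesterification should remove the acetate and leave the silyl ether and the primary chloride.

**Step 11**
Reactants: 19 allylic alcohol
Product: 20 tert-butyl{[(2E,6S)-1-bromo-9-chloro-3-methyl-7-methylidenenon-2-en-6-yl]oxy}dimethylsilane
Conditions: CBr4, PPh3, CH2Cl2, 0 °C; used directly
Reagents that add atoms: carbon tetrabromide BrC(Br)(Br)Br
Why: Appel bromination of the primary allylic alcohol should proceed by SN2 at C9 without allylic transposition.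

**Step 12**
Reactants: 8 N-acyl oxazolidinone; 20 allylic bromide
Product: 22 alkylated imide (S)-4-benzyl-3-[(2R,5E)-6-iodo-5-methyl-2-(side chain of 20)hex-5-enoyl]-1,3-oxazolidin-2-one, via sodium enolate 21 (not isolated)
Conditions: 8 (1.3 equiv), NaN(SiMe3)2 (1.25 equiv), THF, −78 °C; then 20 (1.0 equiv), −78 → −40 °C
Reagents that add atoms: sodium hexamethyldisilazide C[Si](C)(C)[N-][Si](C)(C)C.[Na+] (sodium held in 21 only)
Why: In the Evans alkylation the chelated (Z)-sodium enolate should be attacked by the allylic bromide on the face away from the benzyl group, setting C8 (R) and forming C8–C9; the alkyl chloride and iodoalkene are far less reactive.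

**Step 13**
Reactants: 22 alkylated imide
Product: 24 (2R,5E)-carboxylic acid, via peroxy acid 23 (not isolated)
Conditions: LiOH, H2O2, THF/H2O (3:1), 0 °C; Na2SO3; then 1 M HCl
Reagents that add atoms: hydrogen peroxide OO
Why: Hydroperoxide should attack the exocyclic imide carbonyl selectively (standard auxiliary cleavage) without epimerising C8, and the auxiliary is recovered.

**Step 14**
Reactants: 24 carboxylic acid
Product: 26 diazoketone, via mixed carbonic anhydride 25 (not isolated)
Conditions: isobutyl chloroformate, Et3N, THF, −20 °C; then CH2N2, Et2O, 0 °C → rt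
Reagents that add atoms: isobutyl chloroformate CC(C)COC(Cl)=O (held in 25 only); diazomethane C=[N+]=[N-]
Why: First stage of the Arndt–Eistert homologation: the activated acid should acylate diazomethane, whose carbon becomes C15.

**Step 15**
Reactants: 26 diazoketone
Product: 28 (3R,6E)-homologated acid, via ketene 27 (not isolated)
Conditions: PhCO2Ag (10 mol%), Et3N, THF/H2O (9:1), rt, dark
Reagents that add atoms: water O
Why: In the Wolff rearrangement C8 should migrate with retention, and water should trap the ketene, so the former acyl carbon becomes C16.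

**Step 16**
Reactants: 28 homologated acid
Product: 30 (4R,6R)-hydroxy δ-lactone, via epoxy acid 29 (not isolated)
Conditions: L-fructose-derived Shi ketone (30 mol%), Oxone (2KHSO5·KHSO4·K2SO4), K2CO3, Bu4NHSO4, MeCN/dimethoxymethane/aq. Na2B4O7 buffer (pH 10.5), 0 °C; then citric acid to pH 4, camphorsulfonic acid (cat.), CH2Cl2, rt
Reagents that add atoms: potassium peroxymonosulfate OOS(=O)(=O)[O-].[K+]
Why: Shi epoxidation should pick the most electron-rich (E)-trisubstituted alkene (the iodoalkene and the hindered 1,1-disubstituted alkene react more slowly) and give the (10S,11S)-epoxide under catalyst control; the acid should then open it 6-exo at the secondary C10 with inversion, giving C10 (R) and C11 (S), with the 7-endo opening at tertiary C11 as the competing path.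

**Step 17**
Reactants: 30 hydroxy δ-lactone
Product: 32 (3S,4R,6R)-3-methyl lactone, via dilithio enolate 31 (not isolated)
Conditions: LiN(iPr)2 (2.3 equiv), THF, −78 °C; MeI (3 equiv), −78 → −40 °C; then H2O
Reagents that add atoms: lithium diisopropylamide CC(C)[N-]C(C)C.[Li+] (lithium held in 31 only); iodomethane CI
Why: Enolate alkylation of the δ-lactone should occur anti to the adjacent C8 substituent, giving the 3,4-trans product with C15 (S), which is also the thermodynamic isomer.

**Step 18**
Reactants: 32 methyl lactone chloride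
Product: 33 methyl lactone iodide (alkyl iodide at C3, alkenyl iodide at C4)
Conditions: NaI (10 equiv), acetone, 56 °C, dark
Reagents that add atoms: sodium iodide [Na+].[I-]
Why: Finkelstein exchange at the primary chloride should unveil the C3 iodide; the lactone, silyl ether and iodoalkene are inert.

**Step 19**
Reactants: 33 iodoalkane/iodoalkene
Product: 34 macrocyclic (4E)-triene lactone, C14 silyl ether
Conditions: NiI2 (30 mol%), 4,4′-di-tert-butyl-2,2′-bipyridine (30 mol%), Mn powder (4 equiv), NaI (0.5 equiv), N,N-dimethylacetamide, 40 °C; 33 added by syringe pump over 12 h (final 2 mM)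
Reagents that add atoms: none
Why: Proposed new method: zerovalent nickel (from NiI2 and Mn) should insert into the C(sp2)–I bond, the divalent alkenylnickel iodide should capture the primary radical released from the C(sp3)–I bond by iodine abstraction at a monovalent nickel centre, and reductive elimination from trivalent nickel should form C3–C4. The closest known reaction is the intermolecular nickel-catalysed reductive cross-electrophile coupling of alkenyl halides with primary alkyl halides and its small-ring intramolecular versions; closing a macrocycle this way is the untested element. The 14-membered carbocycle closes by direct sp3–sp2 union with both atoms in the ring; no stereocentre is formed, and the E geometry of C4=C5 should carry over because alkenylnickel species keep their configuration. The step needs discrimination between the two C–I bonds, which their different activation modes (two-electron insertion at sp2, atom abstraction at sp3) should provide. It also needs cyclisation to beat oligomerisation and hydrodehalogenation, which slow addition and the cis-4,6-disubstituted lactone (both arms equatorial, on the same side) should favour. The lactone, tertiary alcohol, silyl ether and exocyclic alkene are not expected to react.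

**Step 20**
Reactants: 34 macrocyclic triene
Product: 35 (4S,5S)-epoxide, C14 silyl ether
Conditions: L-fructose-derived Shi ketone (50 mol%), Oxone (2KHSO5·KHSO4·K2SO4), K2CO3, Bu4NHSO4, MeCN/dimethoxymethane/aq. Na2B4O7 buffer (pH 10.5), −10 → 0 °C; work-up at pH 5
Reagents that add atoms: potassium peroxymonosulfate OOS(=O)(=O)[O-].[K+]
Why: Shi epoxidation should select the only trisubstituted alkene over the hindered exocyclic methylene, and the same catalyst face preference as in step 16 should give the (4S,5S)-oxirane.

**Step 21**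
Reactants: 35 epoxide silyl ether
Product: 36 target CNP0262409.2
Conditions: Bu4NF/AcOH (1:1, 3 equiv), THF, 0 °C → rt
Reagents that add atoms: none
Why: Acetic-acid-buffered fluoride desilylation should free the C14 hydroxyl without generating an alkoxide that could open the oxirane or the lactone.

**Compound list**
1 | hex-5-yn-1-ol | C#CCCCCO | starting material
2 | alkenylalane, (E)-Me2Al–CH=C(Me)(CH2)4–OAlMe2 | C[Al](C)/C=C(\C)CCCCO[Al](C)C | intermediate
3 | (E)-6-iodo-5-methylhex-5-en-1-ol | OCCCC/C(C)=C/I | intermediate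
4 | (E)-6-iodo-5-methylhex-5-enal | O=CCCC/C(C)=C/I | intermediate
5 | (E)-6-iodo-5-methylhex-5-enoic acid | OC(=O)CCC/C(C)=C/I | intermediate
6 | (S)-4-benzyl-1,3-oxazolidin-2-one | O=C1OC[C@H](Cc2ccccc2)N1 | starting material
7 | mixed pivalic anhydride of 5 | CC(C)(C)C(=O)OC(=O)CCC/C(C)=C/I | intermediate
8 | (S)-4-benzyl-3-[(E)-6-iodo-5-methylhex-5-enoyl]-1,3-oxazolidin-2-one | O=C(CCC/C(C)=C/I)N1[C@@H](Cc2ccccc2)COC1=O | intermediate
9 | 3-bromobut-3-en-1-ol | C=C(Br)CCO | starting material
10 | 2-bromo-4-chlorobut-1-ene | C=C(Br)CCCl | intermediate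
11 | geranyl acetate, (2E)-3,7-dimethylocta-2,6-dien-1-yl acetate | CC(C)=CCC/C(C)=C/COC(C)=O | starting material
12 | ozonide of the 6,7-alkene of 11 | CC(=O)OC/C=C(\C)CCC1OOC(C)(C)O1 | intermediate
13 | (2E)-3-methyl-6-oxohex-2-en-1-yl acetate | CC(=O)OC/C=C(\C)CCC=O | intermediate
14 | (4-chlorobut-1-en-2-yl)chromium dichloride | C=C(CCCl)[Cr](Cl)Cl | intermediate
15 | rac-(2E)-9-chloro-6-hydroxy-3-methyl-7-methylidenenon-2-en-1-yl acetate | CC(=O)OC/C=C(\C)CCC(O)C(=C)CCCl | intermediate
16 | (2E)-9-chloro-3-methyl-7-methylidene-6-oxonon-2-en-1-yl acetate | CC(=O)OC/C=C(\C)CCC(=O)C(=C)CCCl | intermediate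
17 | (2E,6S)-9-chloro-6-hydroxy-3-methyl-7-methylidenenon-2-en-1-yl acetate | CC(=O)OC/C=C(\C)CC[C@H](O)C(=C)CCCl | intermediate
18 | (2E,6S)-6-[(tert-butyldimethylsilyl)oxy]-9-chloro-3-methyl-7-methylidenenon-2-en-1-yl acetate | CC(=O)OC/C=C(\C)CC[C@H](O[Si](C)(C)C(C)(C)C)C(=C)CCCl | intermediate
19 | (2E,6S)-6-[(tert-butyldimethylsilyl)oxy]-9-chloro-3-methyl-7-methylidenenon-2-en-1-ol | OC/C=C(\C)CC[C@H](O[Si](C)(C)C(C)(C)C)C(=C)CCCl | intermediate
20 | tert-butyl{[(2E,6S)-1-bromo-9-chloro-3-methyl-7-methylidenenon-2-en-6-yl]oxy}dimethylsilane | BrC/C=C(\C)CC[C@H](O[Si](C)(C)C(C)(C)C)C(=C)CCCl | intermediate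
21 | (Z)-sodium enolate of 8 | [Na+].[O-]/C(=C\CC/C(C)=C/I)N1[C@@H](Cc2ccccc2)COC1=O | intermediate
22 | (S)-4-benzyl-3-{(2R,5E)-2-[(2E,6S)-6-(tert-butyldimethylsilyloxy)-9-chloro-3-methyl-7-methylidenenon-2-en-1-yl]-6-iodo-5-methylhex-5-enoyl}-1,3-oxazolidin-2-one | O=C([C@@H](C/C=C(\C)CC[C@H](O[Si](C)(C)C(C)(C)C)C(=C)CCCl)CC/C(C)=C/I)N1[C@@H](Cc2ccccc2)COC1=O | intermediate
23 | peroxy acid corresponding to 24 (formed as its lithium salt) | OOC(=O)[C@@H](C/C=C(\C)CC[C@H](O[Si](C)(C)C(C)(C)C)C(=C)CCCl)CC/C(C)=C/I | intermediate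
24 | (2R,5E)-2-[(2E,6S)-6-(tert-butyldimethylsilyloxy)-9-chloro-3-methyl-7-methylidenenon-2-en-1-yl]-6-iodo-5-methylhex-5-enoic acid | OC(=O)[C@@H](C/C=C(\C)CC[C@H](O[Si](C)(C)C(C)(C)C)C(=C)CCCl)CC/C(C)=C/I | intermediate
25 | mixed isobutyl carbonic anhydride of 24 | CC(C)COC(=O)OC(=O)[C@@H](C/C=C(\C)CC[C@H](O[Si](C)(C)C(C)(C)C)C(=C)CCCl)CC/C(C)=C/I | intermediate
26 | (3R,6E)-1-diazo-7-iodo-6-methyl-3-[(2E,6S)-6-(tert-butyldimethylsilyloxy)-9-chloro-3-methyl-7-methylidenenon-2-en-1-yl]hept-6-en-2-one | [N-]=[N+]=CC(=O)[C@@H](C/C=C(\C)CC[C@H](O[Si](C)(C)C(C)(C)C)C(=C)CCCl)CC/C(C)=C/I | intermediate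
27 | ketene from Wolff rearrangement of 26 | O=C=C[C@@H](C/C=C(\C)CC[C@H](O[Si](C)(C)C(C)(C)C)C(=C)CCCl)CC/C(C)=C/I | intermediate
28 | (3R,6E)-7-iodo-6-methyl-3-[(2E,6S)-6-(tert-butyldimethylsilyloxy)-9-chloro-3-methyl-7-methylidenenon-2-en-1-yl]hept-6-enoic acid | OC(=O)C[C@@H](C/C=C(\C)CC[C@H](O[Si](C)(C)C(C)(C)C)C(=C)CCCl)CC/C(C)=C/I | intermediate
29 | (10S,11S)-epoxy acid (target numbering): 28 with a 2,3-trans oxirane in place of the side-chain trisubstituted alkene | OC(=O)C[C@@H](C[C@@H]1O[C@@]1(C)CC[C@H](O[Si](C)(C)C(C)(C)C)C(=C)CCCl)CC/C(C)=C/I | intermediate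
30 | (4R,6R)-6-[(2S,5S)-5-(tert-butyldimethylsilyloxy)-8-chloro-2-hydroxy-6-methylideneoctan-2-yl]-4-[(E)-4-iodo-3-methylbut-3-en-1-yl]oxan-2-one | I/C=C(C)/CC[C@@H]1C[C@@H](OC(=O)C1)[C@@](C)(O)CC[C@H](O[Si](C)(C)C(C)(C)C)C(=C)CCCl | intermediate
31 | dilithio species of 30 (lactone enolate and tertiary alkoxide) | I/C=C(C)/CC[C@@H]1C[C@@H](OC([O-])=C1)[C@@](C)([O-])CC[C@H](O[Si](C)(C)C(C)(C)C)C(=C)CCCl.[Li+].[Li+] | intermediate
32 | (3S,4R,6R)-6-[(2S,5S)-5-(tert-butyldimethylsilyloxy)-8-chloro-2-hydroxy-6-methylideneoctan-2-yl]-4-[(E)-4-iodo-3-methylbut-3-en-1-yl]-3-methyloxan-2-one | I/C=C(C)/CC[C@@H]1C[C@@H](OC(=O)[C@H]1C)[C@@](C)(O)CC[C@H](O[Si](C)(C)C(C)(C)C)C(=C)CCCl | intermediate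
33 | (3S,4R,6R)-6-[(2S,5S)-5-(tert-butyldimethylsilyloxy)-2-hydroxy-8-iodo-6-methylideneoctan-2-yl]-4-[(E)-4-iodo-3-methylbut-3-en-1-yl]-3-methyloxan-2-one | I/C=C(C)/CC[C@@H]1C[C@@H](OC(=O)[C@H]1C)[C@@](C)(O)CC[C@H](O[Si](C)(C)C(C)(C)C)C(=C)CCI | intermediate
34 | macrocyclic triene: 14-membered carbocycle with C1 exocyclic methylene, (4E)-C4=C5 (5-methyl), (8R,10R,15S)-δ-lactone bridge, (11S)-hydroxy-11-methyl, (14S)-tert-butyldimethylsilyloxy | C=C1CC/C=C(C)/CC[C@@H]2C[C@@H](OC(=O)[C@H]2C)[C@@](C)(O)CC[C@@H]1O[Si](C)(C)C(C)(C)C | intermediate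
35 | (4S,5S)-4,5-epoxide of 34 | C=C1CC[C@@H]2O[C@@]2(C)CC[C@@H]2C[C@@H](OC(=O)[C@H]2C)[C@@](C)(O)CC[C@@H]1O[Si](C)(C)C(C)(C)C | intermediate
36 | CNP0262409.2: 14-membered carbocycle with C1 exocyclic methylene, (4S,5S)-4,5-epoxy-5-methyl, δ-lactone C8(R)–C15(S, methyl)–C16(=O)–O–C10(R), (11S)-11-hydroxy-11-methyl, (14S)-14-hydroxy | C=C1CC[C@@H]2O[C@@]2(C)CC[C@@H]2C[C@@H](OC(=O)[C@H]2C)[C@@](C)(O)CC[C@@H]1O | target

**Totals**
Total step count: 21. Longest linear sequence: 17 steps (11 → 36, steps 5–21). Steps 1–3 and step 4 are side branches.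

**Steps most likely to fail**

Step 19 (Proposed new method). The alkyl radical may be reduced by the solvent or captured by another chain before it reaches the alkenylnickel centre of its own molecule (hydrodehalogenation, oligomerisation), and the iodoalkene may homocouple. The fallback sets out from 33 and returns at 34. It replaces the radical cross-electrophile manifold by a polar cross-coupling of a preformed organometallic. The tertiary alcohol of 33 is capped (Me3SiOTf, 2,6-lutidine, CH2Cl2, −78 °C) to give the trimethylsilyl ether F1. Zinc dust with LiCl in THF at 40 °C inserts selectively into the C(sp3)–I bond to give the alkylzinc iodide F2. Slow addition of F2 to Pd2(dba)3/tri(2-furyl)phosphine in THF/N-methylpyrrolidone at 50 °C closes the ring by an intramolecular sp3–sp2 Negishi coupling to the silylated macrocycle F3. Aqueous citric acid in methanol removes the trimethylsilyl group and gives 34.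

Step 20. The face preferred by the catalyst may be the one that the ring conformation shields, leading to poor facial selectivity, a stalled reaction or attack on the exocyclic methylene. The fallback sets out from 34 and returns at 35. Oxygen is delivered under substrate control. N-Bromosuccinimide in aqueous THF at 0 °C forms the bromonium ion on the exposed face, and water opens it at the tertiary C5 to give the (4R,5S)-bromohydrin F4. Cs2CO3 in MeCN then closes the oxirane by SN2 at C4, which places oxygen on the face opposite to that reached by a direct electrophilic oxidant. If the exposed face turns out to be the correct one, buffered m-chloroperbenzoic acid is used directly instead.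

Step 21. Once the C14 hydroxyl is free, it or its alkoxide may open the C4–C5 oxirane across the ring (transannular ether formation), and fluoride may attack the lactone. The fallback sets out from 34 and returns at 36. The order is changed so that the oxirane is made last: 34 is desilylated first (Bu4NF, THF, rt) to the diol F5, and the trisubstituted alkene of F5 is then epoxidised with the same L-fructose-derived ketone and Oxone to give 36 directly.

**Further compounds**
F1 | step 19 | trimethylsilyl ether of 33 at the C11 hydroxyl | I/C=C(C)/CC[C@@H]1C[C@@H](OC(=O)[C@H]1C)[C@@](C)(O[Si](C)(C)C)CC[C@H](O[Si](C)(C)C(C)(C)C)C(=C)CCI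
F2 | step 19 | alkylzinc iodide from F1 (zinc at C3) | I/C=C(C)/CC[C@@H]1C[C@@H](OC(=O)[C@H]1C)[C@@](C)(O[Si](C)(C)C)CC[C@H](O[Si](C)(C)C(C)(C)C)C(=C)CC[Zn]I
F3 | step 19 | trimethylsilyl ether of 34 at the C11 hydroxyl | C=C1CC/C=C(C)/CC[C@@H]2C[C@@H](OC(=O)[C@H]2C)[C@@](C)(O[Si](C)(C)C)CC[C@@H]1O[Si](C)(C)C(C)(C)C
F4 | step 20 | (4R,5S)-4-bromo-5-hydroxy bromohydrin of 34 | C=C1CC[C@@H](Br)[C@@](C)(O)CC[C@@H]2C[C@@H](OC(=O)[C@H]2C)[C@@](C)(O)CC[C@@H]1O[Si](C)(C)C(C)(C)C
F5 | step 21 | macrocyclic triene diol (34 without the silyl group) | C=C1CC/C=C(C)/CC[C@@H]2C[C@@H](OC(=O)[C@H]2C)[C@@](C)(O)CC[C@@H]1O
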